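The hydroazulene (azulene numbering) is cut across its seven-membered ring into the two-carbon unit C3a–C4 and the five-carbon unit C5–C8a, which stay linked through C1–C3. One redox-neutral radical–polar (5+2) annulation makes both bonds. A tertiary α-keto radical at C8a closes the cyclopentane onto an enol veratrate (C3a–C8a). The resulting C4 radical is oxidised, and the 2-methylallyl terminus C5 closes the cycloheptenone (C4–C5). The step exploits the 1,4-relation of the C8 ketone and the C4 ester oxygen across the ring fusion. Its precursor is an acyclic α-chloro ketone built from (S)-terpinen-4-ol, whose carbinol carbon becomes C3.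

Key step: step 7

Assumption: commercial (+)-terpinen-4-ol is the (S)-enantiomer and is used enantiopure. Its descriptor changes from S to R along the route only because substituent priorities change.

Step 1
Reactants: 1 (S)-(+)-terpinen-4-ol
Product: 2 triethyl{[(1S)-4-methyl-1-(propan-2-yl)cyclohex-3-en-1-yl]oxy}silane
Conditions: TESOTf, 2,6-lutidine, CH2Cl2, 0 °C to rt
Reagents that add atoms: triethylsilyl trifluoromethanesulfonate, CC[Si](CC)(CC)OS(=O)(=O)C(F)(F)F
Why: Silyl triflate silylation is strong enough for the hindered tertiary alcohol and leaves the carbinol stereocentre (future C3) untouched.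

Step 2
Reactants: 2 TES ether of terpinen-4-ol
Product: 4 (3S)-6-oxo-3-(propan-2-yl)-3-[(triethylsilyl)oxy]heptanal, via secondary ozonide 3 (not isolated)
Conditions: O3, CH2Cl2, −78 °C; then Me2S, −78 °C to rt
Reagents that add atoms: ozone, O=[O+][O-]
Why: Ozonolysis with reductive work-up cleaves the only C=C bond, unveils C4 as the aldehyde and C8a as the methyl ketone carbon, and touches no stereocentre.

Step 3
Reactants: 4 keto aldehyde; 5 3,4-dimethoxybenzoyl chloride
Product: 6 (1E,3R)-6-oxo-3-(propan-2-yl)-3-[(triethylsilyl)oxy]hept-1-en-1-yl 3,4-dimethoxybenzoate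
Conditions: 5, Et3N, DMAP (20 mol %), toluene, 60 °C
Reagents that add atoms: 3,4-dimethoxybenzoyl chloride (5), COc1ccc(C(Cl)=O)cc1OC
Why: DMAP-catalysed O-acylative enolisation (enol ester synthesis) should act on the aldehyde far faster than on the methyl ketone, and anti elimination should place the aroyloxy group trans to the fully substituted C3.

Step 4
Reactants: 6 enol veratrate ketone; 7 dichloromethane
Product: 10 (1E,3R)-6-chloro-6-methyl-7-oxo-3-(propan-2-yl)-3-[(triethylsilyl)oxy]hept-1-en-1-yl 3,4-dimethoxybenzoate (both C6 epimers), via lithium alkoxide 8 (not isolated), via chlorooxirane 9 (not isolated)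
Conditions: 7, LDA added to the mixture, THF, −95 °C; then warm to 40 °C
Reagents that add atoms: dichloromethane (7), ClCCl
Why: In this dichloromethyllithium homologation the carbenoid adds to the ketone, alkoxide 8 closes to chlorooxirane 9, and 9 rearranges with chloride migration to the tertiary α-chloro aldehyde; the new centre is an epimer mixture that step 7 erases.

Step 5
Reactants: 10 α-chloro aldehyde; 11 2-methylallylboronic acid pinacol ester
Product: 13 (1E,3R)-6-chloro-7-hydroxy-6,9-dimethyl-3-(propan-2-yl)-3-[(triethylsilyl)oxy]deca-1,9-dien-1-yl 3,4-dimethoxybenzoate (diastereomer mixture), via pinacol borate 12 (not isolated)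
Conditions: 11, toluene, 40 °C; then aq. NaHCO3 work-up
Reagents that add atoms: 2-methylallylboronic acid pinacol ester (11), CC(=C)CB1OC(C)(C)C(C)(C)O1
Why: Allylboration through a closed six-membered transition state is base-free and selective for the activated aldehyde over ester and chloride, and the new carbinol centre is removed in step 6.

Step 6
Reactants: 13 chlorohydrin
Product: 14 (1E,3R)-6-chloro-6,9-dimethyl-7-oxo-3-(propan-2-yl)-3-[(triethylsilyl)oxy]deca-1,9-dien-1-yl 3,4-dimethoxybenzoate (both C6 epimers)
Conditions: DMP, pyridine, CH2Cl2, 0 °C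
Reagents that add atoms: none
Why: Buffered Dess–Martin oxidation should give the β,γ-unsaturated α′-chloro ketone without moving the alkene into conjugation or disturbing the enol ester.

Step 7
Reactants: 14 α-chloro ketone
Product: 16 (3R,3aS,4S,8aS)-6,8a-dimethyl-8-oxo-3-(propan-2-yl)-3-[(triethylsilyl)oxy]-1,2,3,3a,4,5,8,8a-octahydroazulen-4-yl 3,4-dimethoxybenzoate, via acyloxycarbenium ion 15 (not isolated)
Conditions: fac-Ir(ppy)3 (2 mol %), 2,6-di-tert-butyl-4-methylpyridine, CH2Cl2/(CF3)2CHOH 4:1 (5 mM), blue LEDs (450 nm), 20 °C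
Reagents that add atoms: none
Why: Proposed new method: the excited trivalent iridium complex reduces the C–Cl bond of 14 (both epimers converge) to the planar tertiary α-keto radical at C8a, this electrophilic radical adds to C3a of the electron-rich enol ester, the α-acyloxy radical at C4 is oxidised by the tetravalent iridium complex to ion 15, the CH2 terminus (C5) of the 2-methylallyl group attacks C4, and the tertiary C6 cation loses the carbonyl-acidified C7 proton to the pyridine base, which gives the conjugated enone and closes a redox-neutral cycle. The closest known reaction types are the photoredox coupling of α-halo ketones with enol acetates or silyl enol ethers to 1,4-dicarbonyl compounds by radical–polar crossover and the Prins or type 2 carbonyl-ene closure of seven-membered carbocycles; new is that the oxidised adduct is caught by a tethered alkene instead of being hydrolysed. The cyclopentane closes 5-exo-trig (the radical's only alternatives, 4-exo or 5-endo attack on the methallyl alkene, are slow), and the cycloheptenone closes by attack of the unsubstituted alkene terminus, endo at the alkene and exo at the C=O+ bond. C3a is set in a chair-like 5-hexenyl transition state with the isopropyl group of C3 pseudo-equatorial, which puts the C4 branch trans to isopropyl and cis to OTES; C8a is set in the same event because the acyl branch avoids the aroyloxyvinyl terminus and leaves the methyl group cis to it (trans ring fusion); C4 is set in a chair-like closure with the aroyloxy group equatorial and H4 anti to H3a. The step needs oxidation and ring closure to outrun hydrogen transfer and loss of the aroyl group: hexafluoroisopropanol ties up chloride and supports the cation, and the trans disposition of the two branches rules out collapse of C4 onto the ketone oxygen in a strained trans-fused five-membered ring, so only the seven-membered closure remains. The geometry of the enol ester is lost at the radical stage, so an E/Z mixture converges.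

Step 8
Reactants: 16 TES-protected target
Product: 17 (3R,3aS,4S,8aS)-3-hydroxy-6,8a-dimethyl-8-oxo-3-(propan-2-yl)-1,2,3,3a,4,5,8,8a-octahydroazulen-4-yl 3,4-dimethoxybenzoate (CNP0111132.1)
Conditions: HF·pyridine, THF, 0 °C to rt
Reagents that add atoms: none
Why: Fluoride-mediated desilylation under weakly acidic conditions frees the tertiary alcohol without vinylogous elimination or migration of the veratrate, and no stereocentre is touched.

Compound list
1 | (S)-(+)-terpinen-4-ol | CC1=CC[C@](O)(C(C)C)CC1 | starting material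
2 | triethyl{[(1S)-4-methyl-1-(propan-2-yl)cyclohex-3-en-1-yl]oxy}silane | CC1=CC[C@](O[Si](CC)(CC)CC)(C(C)C)CC1 | intermediate
3 | secondary ozonide of 2 (bridged 1,2,4-trioxolane) | CC12CC[C@@](O[Si](CC)(CC)CC)(C(C)C)CC(OO1)O2 | intermediate (not isolated)
4 | (3S)-6-oxo-3-(propan-2-yl)-3-[(triethylsilyl)oxy]heptanal | CC(=O)CC[C@@](O[Si](CC)(CC)CC)(C(C)C)CC=O | intermediate
5 | 3,4-dimethoxybenzoyl chloride | COc1ccc(C(Cl)=O)cc1OC | starting material
6 | (1E,3R)-6-oxo-3-(propan-2-yl)-3-[(triethylsilyl)oxy]hept-1-en-1-yl 3,4-dimethoxybenzoate | CC(=O)CC[C@@](O[Si](CC)(CC)CC)(C(C)C)/C=C/OC(=O)c1ccc(OC)c(OC)c1 | intermediate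
7 | dichloromethane | ClCCl | starting material
8 | lithium alkoxide of the dichloromethyl carbinol from 6 | CC(O[Li])(C(Cl)Cl)CC[C@@](O[Si](CC)(CC)CC)(C(C)C)/C=C/OC(=O)c1ccc(OC)c(OC)c1 | intermediate (not isolated)
9 | 3-chloro-2-methyloxirane derived from 8 | CC1(OC1Cl)CC[C@@](O[Si](CC)(CC)CC)(C(C)C)/C=C/OC(=O)c1ccc(OC)c(OC)c1 | intermediate (not isolated)
10 | (1E,3R)-6-chloro-6-methyl-7-oxo-3-(propan-2-yl)-3-[(triethylsilyl)oxy]hept-1-en-1-yl 3,4-dimethoxybenzoate, C6 epimers | CC(Cl)(C=O)CC[C@@](O[Si](CC)(CC)CC)(C(C)C)/C=C/OC(=O)c1ccc(OC)c(OC)c1 | intermediate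
11 | 2-methylallylboronic acid pinacol ester | CC(=C)CB1OC(C)(C)C(C)(C)O1 | starting material
12 | pinacol borate of chlorohydrin 13 | CC(=C)CC(OB1OC(C)(C)C(C)(C)O1)C(C)(Cl)CC[C@@](O[Si](CC)(CC)CC)(C(C)C)/C=C/OC(=O)c1ccc(OC)c(OC)c1 | intermediate (not isolated)
13 | (1E,3R)-6-chloro-7-hydroxy-6,9-dimethyl-3-(propan-2-yl)-3-[(triethylsilyl)oxy]deca-1,9-dien-1-yl 3,4-dimethoxybenzoate, diastereomer mixture at C6 and C7 | CC(=C)CC(O)C(C)(Cl)CC[C@@](O[Si](CC)(CC)CC)(C(C)C)/C=C/OC(=O)c1ccc(OC)c(OC)c1 | intermediate
14 | (1E,3R)-6-chloro-6,9-dimethyl-7-oxo-3-(propan-2-yl)-3-[(triethylsilyl)oxy]deca-1,9-dien-1-yl 3,4-dimethoxybenzoate, C6 epimers | CC(=C)CC(=O)C(C)(Cl)CC[C@@](O[Si](CC)(CC)CC)(C(C)C)/C=C/OC(=O)c1ccc(OC)c(OC)c1 | intermediate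
15 | monocyclic acyloxycarbenium ion (cyclopentane closed, C4 cationic) | CC(=C)CC(=O)[C@@]1(C)CC[C@@](O[Si](CC)(CC)CC)(C(C)C)[C@@H]1[CH+]OC(=O)c1ccc(OC)c(OC)c1 | intermediate (not isolated)
16 | (3R,3aS,4S,8aS)-6,8a-dimethyl-8-oxo-3-(propan-2-yl)-3-[(triethylsilyl)oxy]-1,2,3,3a,4,5,8,8a-octahydroazulen-4-yl 3,4-dimethoxybenzoate | COc1ccc(C(=O)O[C@H]2CC(C)=CC(=O)[C@@]3(C)CC[C@@](O[Si](CC)(CC)CC)(C(C)C)[C@H]23)cc1OC | intermediate
17 | (3R,3aS,4S,8aS)-3-hydroxy-6,8a-dimethyl-8-oxo-3-(propan-2-yl)-1,2,3,3a,4,5,8,8a-octahydroazulen-4-yl 3,4-dimethoxybenzoate | COc1ccc(C(=O)O[C@H]2CC(C)=CC(=O)[C@@]3(C)CC[C@@](O)(C(C)C)[C@H]23)cc1OC | target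

Total step count: 8. Longest linear sequence: 8 steps (1 to 17).

Steps most likely to fail

1. Step 7 (Proposed new method).
- What may go wrong: 1,5-hydrogen transfer from the activated C7 methylene to the C4 radical before its oxidation, loss of the aroyl group from the cation before the alkene attacks, or poor facial selectivity at C8a that erodes the trans ring fusion.
- Fallback, from 14 back to 16, splitting the cascade into known operations. The same photocatalyst in wet MeCN with 2,6-lutidine couples the α-chloro ketone with the enol ester in the established way, and hydrolysis of the oxidised adduct should give the cyclopentanecarbaldehyde F1. Me2AlCl in CH2Cl2 at −78 °C should then close the seven-membered ring by a type 2 carbonyl-ene reaction to the 6-methylidene alcohol F2. Acylation with 5 (Et3N, DMAP) should give the 6-methylidene ester F3. DABCO in CH2Cl2 should move the exocyclic alkene into conjugation, which is 16.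

2. Step 4.
- What may go wrong: enolisation of the methyl ketone by the amide base, or attack of the carbenoid on the enol ester carbonyl instead of the ketone.
- Fallback, from 6 back to 10. Corey–Chaykovsky methylenation (Me3SI, KOtBu, THF/DMSO) should give the terminal epoxide F4. Meinwald rearrangement with catalytic Bi(OTf)3 should give the α-methyl aldehyde F5. Enamine-catalysed α-chlorination (NCS, catalytic pyrrolidine, CH2Cl2) should install the tertiary chloride, which is 10.

3. Step 3.
- What may go wrong: β-elimination of the silyloxy group during enolisation, sluggish O-acylation, or competing acylation at the ketone.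
- Fallback, from 4 back to 6. ZnCl2-catalysed addition of 5 across the aldehyde C=O should give the 1-chloroalkyl veratrate F6. E2 dehydrochlorination with DBU in toluene should then deliver 6.

Further compounds
F1 | step 7 | 2-methyl-2-(3-methylbut-3-enoyl)-5-(propan-2-yl)-5-[(triethylsilyl)oxy]cyclopentane-1-carbaldehyde, configuration as in 16 | CC(=C)CC(=O)[C@@]1(C)CC[C@@](O[Si](CC)(CC)CC)(C(C)C)[C@@H]1C=O
F2 | step 7 | 4-hydroxy-8a-methyl-6-methylidene-3-(propan-2-yl)-3-[(triethylsilyl)oxy]decahydroazulen-8-one, configuration as in 16 | O[C@H]1CC(=C)CC(=O)[C@@]2(C)CC[C@@](O[Si](CC)(CC)CC)(C(C)C)[C@H]12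
F3 | step 7 | 6-methylidene isomer of 16 (veratrate of F2) | COc1ccc(C(=O)O[C@H]2CC(=C)CC(=O)[C@@]3(C)CC[C@@](O[Si](CC)(CC)CC)(C(C)C)[C@H]23)cc1OC
F4 | step 4 | 2-methyloxirane from ketone 6 (epimers at the oxirane carbon) | CC1(CO1)CC[C@@](O[Si](CC)(CC)CC)(C(C)C)/C=C/OC(=O)c1ccc(OC)c(OC)c1
F5 | step 4 | (1E,3R)-6-methyl-7-oxo-3-(propan-2-yl)-3-[(triethylsilyl)oxy]hept-1-en-1-yl 3,4-dimethoxybenzoate (C6 epimers) | CC(C=O)CC[C@@](O[Si](CC)(CC)CC)(C(C)C)/C=C/OC(=O)c1ccc(OC)c(OC)c1
F6 | step 3 | 1-chloro-6-oxo-3-(propan-2-yl)-3-[(triethylsilyl)oxy]heptyl 3,4-dimethoxybenzoate (C1 epimers) | CC(=O)CC[C@@](O[Si](CC)(CC)CC)(C(C)C)CC(Cl)OC(=O)c1ccc(OC)c(OC)c1
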